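The dihydropyranone ring C of the flavanone half (O1, C2, C3, C4, C4a, C8a) is disconnected at O1–C8a and C4–C4a. These two bonds sit on neighbouring carbons of ring A, and the C5 oxygen stands beside C4a. That pattern points to a 3-alkoxyaryne. In the key step, 3,5-dimethoxybenzyne inserts into the acyl C–O bond of an (S)-4-aryl-β-lactone that already holds O1, C2, C3 and C4. The four-membered ring grows by two atoms to the six-membered one, ring A arrives complete, and C2 stays untouched. The precursor is the benzyl-protected flavone diaryl ether bearing that β-lactone, made by asymmetric ketene–aldehyde cycloaddition.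

Key step: step 7

Assumption: the quinidine-derived catalyst of the ketene–aldehyde cyclocondensation is taken to direct Si-face attack and so give the (S)-lactone, because the quinine series gives the (R)-lactones of equal substituent ranking; the pseudoenantiomeric catalyst is the remedy if the sense proves opposite.

Remark: the target carbon C2 is (S). The ranking O > aryl > CH2 > H holds at this carbon in the lactone and in both flavanones, so the descriptor stays (S) throughout.

Step 1
Reactants: 1 phloroglucinol; 2 ethyl 3-(4-bromophenyl)-3-oxopropanoate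
Product: 3 bromoflavone diol 2-(4-bromophenyl)-5,7-dihydroxy-4H-chromen-4-one
Conditions: neat, 240 °C (melt or microwave), N2
Reagents that add atoms: none
Why: Mentzer pyrone synthesis, in which the hot β-keto ester loses ethanol to an aroylketene that C-acylates phloroglucinol, the diketone cyclodehydrates to the flavone, and the symmetry of 1 removes any regiochemical question.

Step 2
Reactants: 3 bromoflavone diol
Product: 4 dibenzyl bromoflavone 5,7-bis(benzyloxy)-2-(4-bromophenyl)-4H-chromen-4-one
Conditions: BnBr (3 equiv), K2CO3, DMF, 80 °C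
Reagents that add atoms: benzyl bromide BrCc1ccccc1
Why: Williamson ether synthesis, run with excess bromide and heat because the 5-OH is hydrogen-bonded to the C4 carbonyl and reacts last.

Step 3
Reactants: 4 dibenzyl bromoflavone; 5 4-(benzyloxy)-3-hydroxybenzaldehyde
Product: 6 diaryl ether aldehyde 4-(benzyloxy)-3-{4-[5,7-bis(benzyloxy)-4-oxo-4H-chromen-2-yl]phenoxy}benzaldehyde
Conditions: CuI (10 mol%), N,N-dimethylglycine hydrochloride (30 mol%), Cs2CO3, 1,4-dioxane, 100 °C
Reagents that add atoms: none
Why: Ullmann diaryl ether coupling, in which the bromide para to the electron-poor chromone C2 couples with the caesium phenolate of 5, while aldehyde, benzyl ethers and flavone tolerate carbonate in dioxane.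

Step 4
Reactants: 6 diaryl ether aldehyde
Product: 7 (S)-β-lactone (4S)-4-[4-(benzyloxy)-3-{4-[5,7-bis(benzyloxy)-4-oxo-4H-chromen-2-yl]phenoxy}phenyl]oxetan-2-one
Conditions: AcCl (slow addition), iPr2NEt, O-trimethylsilylquinidine (15 mol%), LiClO4, CH2Cl2/Et2O, −78 to −40 °C
Reagents that add atoms: acetyl chloride CC(Cl)=O
Why: Wynberg-type acyl halide–aldehyde cyclocondensation, in which ketene made in situ is bound by the alkaloid as an acylammonium enolate that adds through a lithium-bridged closed transition state to the Si face of the aldehyde and lactonises, so the catalyst sets the (S) centre that becomes C2.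

Step 5
Reactants: 8 3,5-dimethoxyphenol
Product: 9 2-bromo-3,5-dimethoxyphenol
Conditions: NBS (1.0 equiv), CH2Cl2, −78 °C to rt
Reagents that add atoms: N-bromosuccinimide O=C1CCC(=O)N1Br
Why: Electrophilic aromatic bromination, which should favour C2 (ortho to OH, para to a methoxy group) over C4 because C4 is flanked by two methoxy groups, with C2 and C6 equivalent by symmetry.

Step 6
Reactants: 9 2-bromo-3,5-dimethoxyphenol
Product: 12 silylaryl triflate 3,5-dimethoxy-2-(trimethylsilyl)phenyl trifluoromethanesulfonate, via aryl trimethylsilyl ether 10 (not isolated), via lithium 2-silylphenolate 11 (not isolated)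
Conditions: HN(SiMe3)2, THF, 70 °C, evaporate; n-BuLi, THF, −78 °C to rt; Tf2O, −78 °C
Reagents that add atoms: hexamethyldisilazane C[Si](C)(C)N[Si](C)(C)C; trifluoromethanesulfonic anhydride O=S(=O)(OS(=O)(=O)C(F)(F)F)C(F)(F)F
Why: O-silylation, bromine–lithium exchange and retro-Brook migration of silicon from oxygen to the lithiated carbon give phenolate 11, which Tf2O traps at oxygen, the standard entry to ortho-silylaryl triflates.

Step 7
Reactants: 7 (S)-β-lactone; 12 silylaryl triflate
Product: 16 protected flavanone–flavone (2S)-2-[4-(benzyloxy)-3-{4-[5,7-bis(benzyloxy)-4-oxo-4H-chromen-2-yl]phenoxy}phenyl]-5,7-dimethoxy-2,3-dihydro-4H-chromen-4-one, via 3,5-dimethoxybenzyne 13 (not isolated), via caesium alkoxide acyl fluoride 14 (not isolated), via aryl caesium acyl fluoride 15 (not isolated)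
Conditions: 12 (2 equiv, slow addition), CsF (4 equiv), 18-crown-6, THF, 0 °C to rt; pH 6 buffer quench
Reagents that add atoms: none
Why: Proposed new method: fluoride plays two parts, releasing aryne 13 from 12 and reversibly opening the strained lactone 7 at the acyl carbon to alkoxide 14, whose oxygen adds to 13 to give aryl anion 15, which attacks its own acyl fluoride and returns fluoride, so the two aryne carbons end up between the ring oxygen and the carbonyl carbon of the lactone and the four-membered ring becomes the six-membered ring C. The closest known reaction types are the aryne insertion into the N–C(=O) bond of β-lactams (2,3-dihydroquinolin-4-ones by the same four-to-six ring growth), the C–O insertion of arynes into carboxylic acids and the salicylate–aryne annulation to xanthones, whereas the acyl C–O bond of a lactone has not been used in this way. The one ring closure is a 6-exo-trig addition–elimination of the aryl anion at the acyl fluoride. No new stereocentre is formed, because C2 is C4 of the lactone, none of its four bonds is broken, and the (S) configuration is carried over with retention. The step needs regioselectivity at the aryne, and the methoxy group beside the triple bond secures it, since its inductive pull and the resulting distortion send the nucleophilic oxygen to the remote aryne carbon (future C8a) and place the carbanion, hence the acyl group, next to that methoxy group (future C4a beside C5), while the symmetry of 8 allows only one aryne. It also needs capture of 14 to outrun β-elimination and fluoride attack at the benzylic carbon, which the low stationary concentration of 14 (fast reclosure to 7), the aprotic solvent, the low temperature and the excess of 12 are meant to secure.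

Step 8
Reactants: 16 protected flavanone–flavone
Product: 17 target (2S)-2-{3-[4-(5,7-dihydroxy-4-oxo-4H-chromen-2-yl)phenoxy]-4-hydroxyphenyl}-5-hydroxy-7-methoxy-2,3-dihydro-4H-chromen-4-one
Conditions: BCl3 (10 equiv), pentamethylbenzene (10 equiv), CH2Cl2, −78 to 0 °C; MeOH, pH 5 buffer
Reagents that add atoms: none
Why: Lewis acid ether cleavage, in which BCl3 removes the three benzyl groups as cations caught by pentamethylbenzene (Friedel–Crafts capture) and, chelated between C4=O and the 5-methoxy oxygen, cleaves only that methyl ether, so the unchelated 7-OMe, the diaryl ether and the base-sensitive C2 centre should survive.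

Compound list
1 | phloroglucinol | Oc1cc(O)cc(O)c1 | starting material
2 | ethyl 3-(4-bromophenyl)-3-oxopropanoate | CCOC(=O)CC(=O)c1ccc(Br)cc1 | starting material
3 | 2-(4-bromophenyl)-5,7-dihydroxy-4H-chromen-4-one | O=c1cc(-c2ccc(Br)cc2)oc2cc(O)cc(O)c12 | intermediate
4 | 5,7-bis(benzyloxy)-2-(4-bromophenyl)-4H-chromen-4-one | O=c1cc(-c2ccc(Br)cc2)oc2cc(OCc3ccccc3)cc(OCc3ccccc3)c12 | intermediate
5 | 4-(benzyloxy)-3-hydroxybenzaldehyde | O=Cc1ccc(OCc2ccccc2)c(O)c1 | starting material
6 | 4-(benzyloxy)-3-{4-[5,7-bis(benzyloxy)-4-oxo-4H-chromen-2-yl]phenoxy}benzaldehyde | O=Cc1ccc(OCc2ccccc2)c(Oc2ccc(-c3cc(=O)c4c(OCc5ccccc5)cc(OCc5ccccc5)cc4o3)cc2)c1 | intermediate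
7 | (4S)-4-[4-(benzyloxy)-3-{4-[5,7-bis(benzyloxy)-4-oxo-4H-chromen-2-yl]phenoxy}phenyl]oxetan-2-one | O=C1C[C@@H](c2ccc(OCc3ccccc3)c(Oc3ccc(-c4cc(=O)c5c(OCc6ccccc6)cc(OCc6ccccc6)cc5o4)cc3)c2)O1 | intermediate
8 | 3,5-dimethoxyphenol | COc1cc(O)cc(OC)c1 | starting material
9 | 2-bromo-3,5-dimethoxyphenol | COc1cc(O)c(Br)c(OC)c1 | intermediate
10 | (2-bromo-3,5-dimethoxyphenoxy)trimethylsilane | COc1cc(O[Si](C)(C)C)c(Br)c(OC)c1 | intermediate
11 | lithium 3,5-dimethoxy-2-(trimethylsilyl)phenolate | [Li+].COc1cc([O-])c([Si](C)(C)C)c(OC)c1 | intermediate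
12 | 3,5-dimethoxy-2-(trimethylsilyl)phenyl trifluoromethanesulfonate | COc1cc(OC)c([Si](C)(C)C)c(OS(=O)(=O)C(F)(F)F)c1 | intermediate
13 | 3,5-dimethoxybenzyne (1,2-didehydro-3,5-dimethoxybenzene) | COC1=CC(OC)=CC#C1 | intermediate
14 | caesium (1S)-1-aryl-3-fluoro-3-oxopropan-1-olate (aryl group as in 7) | [Cs+].[O-][C@H](c1ccc(OCc2ccccc2)c(Oc2ccc(-c3cc(=O)c4c(OCc5ccccc5)cc(OCc5ccccc5)cc4o3)cc2)c1)CC(F)=O | intermediate
15 | caesium 2-[(1S)-1-aryl-3-fluoro-3-oxopropoxy]-4,6-dimethoxyphenyl anion (carbanion between the ether carbon and a methoxy carbon; aryl group as in 7) | [Cs+].COc1cc(OC)[c-]c(O[C@H](c2ccc(OCc3ccccc3)c(Oc3ccc(-c4cc(=O)c5c(OCc6ccccc6)cc(OCc6ccccc6)cc5o4)cc3)c2)CC(F)=O)c1 | intermediate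
16 | (2S)-2-[4-(benzyloxy)-3-{4-[5,7-bis(benzyloxy)-4-oxo-4H-chromen-2-yl]phenoxy}phenyl]-5,7-dimethoxy-2,3-dihydro-4H-chromen-4-one | COc1cc(OC)c2c(c1)O[C@H](c1ccc(OCc3ccccc3)c(Oc3ccc(-c4cc(=O)c5c(OCc6ccccc6)cc(OCc6ccccc6)cc5o4)cc3)c1)CC2=O | intermediate
17 | (2S)-2-{3-[4-(5,7-dihydroxy-4-oxo-4H-chromen-2-yl)phenoxy]-4-hydroxyphenyl}-5-hydroxy-7-methoxy-2,3-dihydro-4H-chromen-4-one | COc1cc(O)c2c(c1)O[C@H](c1ccc(O)c(Oc3ccc(-c4cc(=O)c5c(O)cc(O)cc5o4)cc3)c1)CC2=O | target

Total step count: 8. Longest linear sequence: 6 (steps 1, 2, 3, 4, 7, 8).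

Steps most likely to fail

1. Step 7.
- What may go wrong:
  - Base-induced β-elimination of the lactone or of the opened alkoxide, followed by unselective ring closure, would erode the configuration at C2.
  - Fluoride may attack the benzylic carbon.
  - The aryl anion may be protonated before acyl transfer.
  - Other sinks may consume the aryne while the lactone stays closed.
- Fallback: a known catalytic asymmetric oxa-Michael route that sets out from 6 and comes back at 16. Commercial 2'-hydroxy-4',6'-dimethoxyacetophenone is C-acylated (LiN(SiMe3)2, di-tert-butyl dicarbonate) to tert-butyl 3-(2-hydroxy-4,6-dimethoxyphenyl)-3-oxopropanoate F1. Knoevenagel condensation of this ester with 6 (piperidine, AcOH, toluene) should give the alkylidene β-keto ester F2 as an E/Z mixture. A cinchona-derived bifunctional thiourea, in the pseudoenantiomeric series that leads to (S), closes the ring by intramolecular oxa-Michael addition to the tert-butyl (2S)-flavanone-3-carboxylate F3. TsOH in toluene at 80 °C then removes the ester group to give 16.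

2. Step 4.
- What may go wrong:
  - Addition to an electron-rich and poorly soluble aromatic aldehyde may be sluggish, so ketene dimerisation wins.
  - Facial selectivity may be poor.
  - The para-alkoxyaryl lactone may ionise and decarboxylate on work-up.
- Fallback: aldol first, ring closure second, setting out from 6 and coming back at 7. A Mukaiyama aldol addition of 1-(tert-butylthio)-1-(trimethylsilyloxy)ethene to 6 under (S)-BINOL/Ti(OiPr)4 in Et2O (Si-face attack) should give the silylated aldol thioester F4. Dilute HCl frees the S-tert-butyl (S)-β-hydroxy thioester F5, and LiOH in aqueous THF gives the (S)-β-hydroxy acid F6. Carboxyl activation with benzenesulfonyl chloride in pyridine at 0 °C closes the lactone 7 with retention, because the carbinol C–O bond is not touched.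

3. Step 8.
- What may go wrong:
  - Lewis acid induced ionisation of the benzylic C2–O1 bond with reclosure would cause racemisation.
  - Cleavage of the chelated methyl ether may be incomplete.
  - The 7-methyl ether may be lost.
  - The freed phenols may be C-benzylated.
- Fallback: the two kinds of ether are cleaved in separate operations, setting out from 16 and coming back at 17. Neutral hydrogenolysis (H2, Pd/C, EtOAc/MeOH) removes the benzyl groups and should give the 5-O-methyl triphenol F7. A small excess of AlCl3 in MeCN at rt then has only the chelated 5-methyl ether to cleave and gives 17.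

Further compounds
F1 | step 7 | tert-butyl 3-(2-hydroxy-4,6-dimethoxyphenyl)-3-oxopropanoate | COc1cc(O)c(C(=O)CC(=O)OC(C)(C)C)c(OC)c1
F2 | step 7 | tert-butyl 2-(2-hydroxy-4,6-dimethoxybenzoyl)-3-aryl-prop-2-enoate (aryl group as in 6, E/Z mixture) | COc1cc(O)c(C(=O)C(=Cc2ccc(OCc3ccccc3)c(Oc3ccc(-c4cc(=O)c5c(OCc6ccccc6)cc(OCc6ccccc6)cc5o4)cc3)c2)C(=O)OC(C)(C)C)c(OC)c1
F3 | step 7 | tert-butyl (2S)-2-aryl-5,7-dimethoxy-4-oxo-chromane-3-carboxylate (aryl group as in 16, C3 enolisable and undefined) | COc1cc(OC)c2c(c1)O[C@H](c1ccc(OCc3ccccc3)c(Oc3ccc(-c4cc(=O)c5c(OCc6ccccc6)cc(OCc6ccccc6)cc5o4)cc3)c1)C(C(=O)OC(C)(C)C)C2=O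
F4 | step 4 | S-tert-butyl (3S)-3-aryl-3-(trimethylsilyloxy)propanethioate (aryl group as in 7) | C[Si](C)(C)O[C@H](c1ccc(OCc2ccccc2)c(Oc2ccc(-c3cc(=O)c4c(OCc5ccccc5)cc(OCc5ccccc5)cc4o3)cc2)c1)CC(=O)SC(C)(C)C
F5 | step 4 | S-tert-butyl (3S)-3-aryl-3-hydroxypropanethioate (aryl group as in 7) | O[C@H](c1ccc(OCc2ccccc2)c(Oc2ccc(-c3cc(=O)c4c(OCc5ccccc5)cc(OCc5ccccc5)cc4o3)cc2)c1)CC(=O)SC(C)(C)C
F6 | step 4 | (3S)-3-aryl-3-hydroxypropanoic acid (aryl group as in 7) | O[C@H](c1ccc(OCc2ccccc2)c(Oc2ccc(-c3cc(=O)c4c(OCc5ccccc5)cc(OCc5ccccc5)cc4o3)cc2)c1)CC(=O)O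
F7 | step 8 | (2S)-2-{3-[4-(5,7-dihydroxy-4-oxo-4H-chromen-2-yl)phenoxy]-4-hydroxyphenyl}-5,7-dimethoxy-2,3-dihydro-4H-chromen-4-one | COc1cc(OC)c2c(c1)O[C@H](c1ccc(O)c(Oc3ccc(-c4cc(=O)c5c(O)cc(O)cc5o4)cc3)c1)CC2=O
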